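**Remark on the chemistry:** ring A of the target carries three C-methyl groups, so the phenol that enters the ester bond must be methyl 2,4-dihydroxy-3,5,6-trimethylbenzoate; the readily available methyl 2,4-dihydroxy-3,6-dimethylbenzoate is one methyl short (C3 of ring A is still C–H) and is therefore used as an intermediate that receives one C-methylation, not as the coupling partner.

**Position labels:** ring A is C1 (CO2CH3), C2 (CH3), C3 (CH3), C4 (aroyloxy O), C5 (CH3), C6 (OH); ring B is C1' (C=O), C2' (CH3), C3' (Cl), C4' (OH), C5' (CH3), C6' (OCH3). Locants inside compound names follow nomenclature rules and may differ from these labels.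

## Structural features

The target is a depside without any stereocentre: two hexasubstituted benzene rings, ring A and ring B, are held together only by an aryl ester between the C1' carbonyl carbon of ring B and the C4 oxygen of ring A. Ring A is a methyl salicylate with methyl groups at C2, C3 and C5 and a C6 hydroxyl hydrogen-bonded to the ester carbonyl; ring B carries methyl groups at C2' and C5', chlorine at C3', a free hydroxyl at C4' and a methoxy group at C6'. Since the target has no stereocentres, none stand next to each other; the only sp3 centres of the plan (C1', C2' and C5' in 3 and 4, the first two adjacent) are transient and disappear on aromatisation. The fragile groups are the aryl ester (cleaved by hydroxide, alkoxide and amines), the methyl ester, the aryl chloride (lost under hydrogenolysis) and the electron-rich phenols (oxidation, over-halogenation). The real difficulty lies in three places: every ring position is occupied, so substituents must be placed by construction and not by late aromatic substitution; the two oxygens of ring B must end up different (C6' methylated, C4' free); and the ester bond joins a benzoic acid with two ortho substituents to a phenol with two ortho methyl groups. The key step exploits the resorcinol pattern of ring B: oxygen at C4' and C6' with the C5' methyl between them, the carboxyl carbon on C1' and a methyl on C2' are exactly a 2,4-dioxocyclohexane-1-carboxylate made from a β-keto ester (C1', C6', C5' and its methyl) and a crotonate (C2' and its methyl, C3', C4'). C3' is the one carbon this construction leaves unsubstituted, so it becomes the only aromatic C–H of ring B and the chlorination site; the same aromatised ring with one more methyl at C3 is ring A, so one annulation feeds both halves.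

## Logic of the disconnections

**14 to 13.** The C3'–Cl bond is cut first. Chlorine would not survive the hydrogenolysis that frees the C4' hydroxyl, and in 13 the carbon C3' is the single aromatic C–H of the whole molecule and lies ortho to that free hydroxyl. The gain is that all earlier intermediates are halogen-free. The forward step must deliver one equivalent of a mild electrophilic chlorine and leave the fully substituted ring A alone.

**13 to 12.** The C4' hydroxyl is traced back to its benzyl ether; the bond broken in the forward sense is O–CH2Ph. The C4' oxygen has to be masked during ester formation, otherwise the acid would acylate itself. A benzyl ether is chosen because it is cleaved in neutral medium, where the aryl ester is safe. The demand is that no halogen is present at that stage.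

**12 to 10 and 7.** The ester bond C1'(=O)–O(C4) is cut, the only bond between the rings. This is the convergent cut and gives two pieces of similar size. The forward step must acylate the hindered C4 oxygen of 7 with a hindered acid and leave the C6 hydroxyl untouched; the hydrogen bond of C6–OH to the ring A ester provides that distinction, and an acylium-type activation is needed to overcome the crowding.

**7 to 6 to 5.** The C3–CH3 bond of ring A is cut by way of a formyl group. C3 is the only unsubstituted carbon of 5 and is ortho to one hydroxyl and para to the other, so a one-carbon electrophile must enter there. The gain is that ring A is reduced to the same compound that serves ring B. The demand is a reduction of the aryl aldehyde to methyl that leaves the ester intact.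

**10 to 9 to 8 to 5.** The acid is traced to its methyl ester, then the C6'–O–CH3 and C4'–O–CH2Ph bonds are cut in that order. The order follows reactivity: the C4' hydroxyl is free and more acidic, the C6' hydroxyl is hydrogen-bonded, so benzyl goes on first and methyl second. The demands are a clean mono-benzylation, a forced methylation and hydrolysis of an ester flanked by two ortho substituents.

**5 to 4.** Two hydrogens are added back across C2'–C3'. A resorcinol is one oxidation level above a cyclohexane-1,3-dione, and the dione is available by condensation. The forward step must dehydrogenate without loss of oxygen or of the ester.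

**4 to 3 to 1 and 2.** The C4'–C5' bond is cut (retro-Claisen) and then the C1'–C2' bond (retro-Michael). This places every carbon substituent of the ring from two commercial esters and removes the ring altogether. The forward step must use the donor at its doubly activated carbon and close only the six-membered ring.

## Other disconnections considered

**Alternative 1:** the cut removes the C2'–CH3 and C1'–CO2H bonds of ring B. In the forward sense the aryne released from the iodoaryl triflate A2 would take up a methyl Grignard reagent at C2'; the arylmagnesium left at C1', next to the methoxy group, would be trapped with carbon dioxide to give acid A1.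
- In its favour: two carbon–carbon bonds form in one flask, and the methoxy group steers the nucleophile to the remote aryne carbon by inductive stabilisation of the developing C1' carbanion.
- Better than the chosen plan on one point: A1 is a free acid, so the hydrolysis of a hindered ester (step 7) is not needed. Its silyl ether is also indifferent to hydrogenolysis, which would allow the chlorine to be introduced before the coupling.
- Against it: A2 needs three different oxygen substituents, an iodine and a methyl on one ring. The two oxygens flanking the methyl are equivalent in any simple trioxygenated precursor and would have to be told apart statistically, and the iodine has to choose C1' over C3'. The difficulty is moved into the precursor.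
- Comparison: the chosen plan fixes regiochemistry through connectivity in a condensation under alkoxide, whereas this route relies on a directing effect in cryogenic organometallic chemistry. A1 would probably cost more steps than 10 and serves only ring B, while 5 serves both rings.

**Alternative 2:** the cut removes three ring bonds of ring A (C5–C6, C3–C4 and C1–C6). In the forward sense cyclobutenone A4 opens on heating to a vinylketene, which adds the siloxyalkyne A5 in a [2+2] sense; four-electron opening and six-electron closure then give phenol A3.
- In its favour: five contiguous substituents are placed in one operation with regiochemistry dictated by the mechanism, and the two oxygens emerge differentiated.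
- Better than the chosen plan on one point: the C2 and C3 methyl groups are set by construction, so the formylation and reduction of steps 3 and 4 are not needed.
- Against it: A3 still lacks the C1 carboxyl, which must be introduced ortho to the free hydroxyl next to the C2 methyl (a Kolbe–Schmitt-type carboxylation and esterification). A4 and A5 each need a multistep preparation and are thermally sensitive. The differentiation of the oxygens buys nothing, because in 7 the hydrogen bond already distinguishes them and the silyl group sits on the very oxygen that must be free for coupling.
- Comparison: both plans give complete regiocontrol of ring A. The chosen plan reaches 7 in two steps from 5; the benzannulation route would need several times that.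

**Alternative 3:** the cut removes C2'–C3' and C1'–C6' of ring B with the ester bond already in place. In the forward sense diene A8 adds across the triple bond of the ring A aryl but-2-ynoate A7, and loss of methanol and of the silyl group aromatises the adduct to A6, which is identical with 13.
- In its favour: the ester bond would be made from a small, unhindered acetylenic acid, so the crowded aroyl transfer of step 8 is avoided (a point on which it is better). The diene delivers C4'–OH and C6'–OCH3 already differentiated, so benzylation, methylation, hydrolysis and hydrogenolysis are not needed (a clear advantage in step count). The polarity of diene and ynoate matches the required regiochemistry.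
- Against it: A7 is an internal alkyne with a methyl on its β-carbon and is a poor dienophile. A8 carries a methyl on the ketene acetal terminus and is hindered and hydrolytically labile. The hydrogen-bonded phenol of A7 can protonate the diene, and the aryl ester of A7 can acylate it. Forcing thermal conditions would strain all of these weaknesses.
- Comparison: both plans share ring A and the final chlorination. The chosen plan spends about five more operations, each of an established type, whereas this one stakes everything on one cycloaddition that must create a hexasubstituted benzene from two hindered partners.

Key step: step 1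

## Route

Compound 5 is made once and divided: one part goes to ring A (steps 3 and 4), the other to ring B (steps 5 to 7). It is also an article of commerce, which secures the ring A branch independently.

Step 1
Reactants: 1 methyl 3-oxopentanoate; 2 methyl (E)-but-2-enoate
Product: 4 methyl 3,6-dimethyl-2,4-dioxocyclohexane-1-carboxylate, via Michael adduct 3 (not isolated)
Conditions: NaOMe (1.1 equiv), MeOH, reflux; then aq. HCl, 0 °C
Reagents that add atoms: none
Why: Michael–Claisen (dihydroresorcinol) annulation, the reaction type by which acetoacetates and crotonates give dihydroorsellinates. NaOMe removes the doubly activated proton of 1 at C1', and this enolate adds to the β-carbon of 2 (C2'), forming C1'–C2' and giving 3. Proton transfer moves the charge to the ketone α-methylene of 3 (C5'), whose enolate attacks the crotonate-derived ester carbon (C4') and expels methoxide, forming C4'–C5'; the ring closes in the 6-(enolendo)-exo-trig mode, which is stereoelectronically allowed for enolates. The dione is far more acidic than methanol and is held as its sodium enolate, which pulls the reversible Michael and Claisen equilibria forward until acidification releases 4. The three sp3 centres (C1', C2', C5') arise without control and need none, because all three become sp2 in step 2. The selectivity that matters is the donor site: with one equivalent of alkoxide only the monoanion at C1' exists, so C2' is attached to C1' and not to C5'. The ring size is secured by the substrate, since every other enolate–carbonyl pairing within 3 would close a four-membered ring, and ester exchange is invisible because base and both esters are methoxy.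

Step 2
Reactants: 4 methyl 3,6-dimethyl-2,4-dioxocyclohexane-1-carboxylate
Product: 5 methyl 2,4-dihydroxy-3,6-dimethylbenzoate
Conditions: 10% Pd/C, mesitylene, reflux, N2 stream
Reagents that add atoms: none
Why: Catalytic dehydrogenation of a dihydroresorcinol to a resorcinol; in its enol forms 4 has only the C2'–C3' unit saturated, loss of one H2 there is driven by aromatisation and by removal of hydrogen in the gas stream, and all stereocentres are erased.

Step 3
Reactants: 5 methyl 2,4-dihydroxy-3,6-dimethylbenzoate
Product: 6 methyl 3-formyl-4,6-dihydroxy-2,5-dimethylbenzoate (formyl on the one ring position that is free in 5, C3 of ring A)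
Conditions: Cl2CHOMe, TiCl4, CH2Cl2, 0 °C to rt; then aq. HCl
Reagents that add atoms: dichloromethyl methyl ether, COC(Cl)Cl; water, O
Why: Rieche formylation; the titanium phenoxide directs the electrophile to the only unsubstituted carbon, which is ortho to one hydroxyl and para to the other, and aqueous work-up should release the aldehyde.

Step 4
Reactants: 6 methyl 3-formyl-4,6-dihydroxy-2,5-dimethylbenzoate
Product: 7 methyl 2,4-dihydroxy-3,5,6-trimethylbenzoate
Conditions: Et3SiH (3 equiv), CF3CO2H, CH2Cl2, 0 °C to rt
Reagents that add atoms: none
Why: Ionic hydrogenation; hydride adds to the protonated aldehyde, the benzylic alcohol ionises to a cation stabilised by the ortho and para hydroxyls and takes a second hydride, while the ester is inert and the fully substituted ring cannot form diarylmethanes.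

Step 5
Reactants: 5 methyl 2,4-dihydroxy-3,6-dimethylbenzoate
Product: 8 methyl 4-(benzyloxy)-2-hydroxy-3,6-dimethylbenzoate
Conditions: BnBr (1.05 equiv), K2CO3, acetone, reflux
Reagents that add atoms: benzyl bromide, BrCc1ccccc1
Why: Williamson etherification; the hydroxyl para to the ester (C4' oxygen) is the more acidic and unencumbered one, whereas the ortho hydroxyl is held in a hydrogen bond to the ester and should stay free with one equivalent of halide.

Step 6
Reactants: 8 methyl 4-(benzyloxy)-2-hydroxy-3,6-dimethylbenzoate
Product: 9 methyl 4-(benzyloxy)-2-methoxy-3,6-dimethylbenzoate
Conditions: MeI (excess), K2CO3, DMF, 60 °C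
Reagents that add atoms: iodomethane, CI
Why: Williamson O-methylation of the remaining hydrogen-bonded phenol (C6' oxygen) under forcing conditions in a dipolar aprotic solvent; there is no other nucleophilic site.

Step 7
Reactants: 9 methyl 4-(benzyloxy)-2-methoxy-3,6-dimethylbenzoate
Product: 10 4-(benzyloxy)-2-methoxy-3,6-dimethylbenzoic acid
Conditions: KOH, DMSO–H2O, 90 °C; then aq. HCl, 0 °C
Reagents that add atoms: potassium hydroxide, [K+].[OH-]
Why: Saponification of a doubly ortho-substituted benzoate; poorly solvated hydroxide in DMSO should reach the hindered acyl carbon, the benzyl and methyl ethers are inert to base, and cold acidification avoids protodecarboxylation of the electron-rich acid.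

Step 8
Reactants: 10 4-(benzyloxy)-2-methoxy-3,6-dimethylbenzoic acid; 7 methyl 2,4-dihydroxy-3,5,6-trimethylbenzoate
Product: 12 methyl 4-{[4-(benzyloxy)-2-methoxy-3,6-dimethylbenzoyl]oxy}-2-hydroxy-3,5,6-trimethylbenzoate, via mixed trifluoroacetic anhydride 11 (not isolated)
Conditions: (CF3CO)2O, toluene, rt; then aq. NaHCO3
Reagents that add atoms: none
Why: Mixed-anhydride esterification of the depside type; 11, from an electron-rich acid with two ortho substituents, ionises readily towards a linear acylium ion that is slim enough to reach the C4 oxygen of 7 between its two methyl groups, while the C6 hydroxyl is tied to the ester by a hydrogen bond and ring A has no C–H for C-acylation.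

Step 9
Reactants: 12 methyl 4-{[4-(benzyloxy)-2-methoxy-3,6-dimethylbenzoyl]oxy}-2-hydroxy-3,5,6-trimethylbenzoate
Product: 13 methyl 2-hydroxy-4-[(4-hydroxy-2-methoxy-3,6-dimethylbenzoyl)oxy]-3,5,6-trimethylbenzoate
Conditions: H2 (1 atm), 10% Pd/C, EtOAc, rt
Reagents that add atoms: none
Why: Hydrogenolysis of an aryl benzyl ether in neutral medium; both esters and both arenes are unaffected, and no halogen is yet present to be lost.

Step 10
Reactants: 13 methyl 2-hydroxy-4-[(4-hydroxy-2-methoxy-3,6-dimethylbenzoyl)oxy]-3,5,6-trimethylbenzoate
Product: 14 methyl 4-[(3-chloro-4-hydroxy-6-methoxy-2,5-dimethylbenzoyl)oxy]-2-hydroxy-3,5,6-trimethylbenzoate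
Conditions: NCS (1.05 equiv), DMF, 0 °C to rt, dark
Reagents that add atoms: N-chlorosuccinimide, O=C1CCC(=O)N1Cl
Why: Electrophilic aromatic chlorination of a phenol; C3' is the only aromatic C–H in the molecule and is ortho to the free C4' hydroxyl, whereas ring A is fully substituted and could react only by slower dearomatising ipso attack.

## Compound list

1 | methyl 3-oxopentanoate | CCC(=O)CC(=O)OC | starting material
2 | methyl (E)-but-2-enoate | C/C=C/C(=O)OC | starting material
3 | dimethyl 3-methyl-2-propanoylpentanedioate (mixture of diastereomers, racemic) | CCC(=O)C(C(=O)OC)C(C)CC(=O)OC | intermediate (not isolated)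
4 | methyl 3,6-dimethyl-2,4-dioxocyclohexane-1-carboxylate (mixture of stereoisomers and enol tautomers) | COC(=O)C1C(C)CC(=O)C(C)C1=O | intermediate
5 | methyl 2,4-dihydroxy-3,6-dimethylbenzoate | COC(=O)c1c(C)cc(O)c(C)c1O | intermediate
6 | methyl 3-formyl-4,6-dihydroxy-2,5-dimethylbenzoate | COC(=O)c1c(C)c(C=O)c(O)c(C)c1O | intermediate
7 | methyl 2,4-dihydroxy-3,5,6-trimethylbenzoate | COC(=O)c1c(C)c(C)c(O)c(C)c1O | intermediate
8 | methyl 4-(benzyloxy)-2-hydroxy-3,6-dimethylbenzoate | COC(=O)c1c(C)cc(OCc2ccccc2)c(C)c1O | intermediate
9 | methyl 4-(benzyloxy)-2-methoxy-3,6-dimethylbenzoate | COC(=O)c1c(C)cc(OCc2ccccc2)c(C)c1OC | intermediate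
10 | 4-(benzyloxy)-2-methoxy-3,6-dimethylbenzoic acid | OC(=O)c1c(C)cc(OCc2ccccc2)c(C)c1OC | intermediate
11 | 4-(benzyloxy)-2-methoxy-3,6-dimethylbenzoic trifluoroacetic anhydride | O=C(OC(=O)C(F)(F)F)c1c(C)cc(OCc2ccccc2)c(C)c1OC | intermediate (not isolated)
12 | methyl 4-{[4-(benzyloxy)-2-methoxy-3,6-dimethylbenzoyl]oxy}-2-hydroxy-3,5,6-trimethylbenzoate | COC(=O)c1c(C)c(C)c(OC(=O)c2c(C)cc(OCc3ccccc3)c(C)c2OC)c(C)c1O | intermediate
13 | methyl 2-hydroxy-4-[(4-hydroxy-2-methoxy-3,6-dimethylbenzoyl)oxy]-3,5,6-trimethylbenzoate | COC(=O)c1c(C)c(C)c(OC(=O)c2c(C)cc(O)c(C)c2OC)c(C)c1O | intermediate
14 | methyl 4-[(3-chloro-4-hydroxy-6-methoxy-2,5-dimethylbenzoyl)oxy]-2-hydroxy-3,5,6-trimethylbenzoate | COC(=O)c1c(C)c(C)c(OC(=O)c2c(C)c(Cl)c(O)c(C)c2OC)c(C)c1O | target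

## Step count and least certain steps

Total step count: 10. Longest linear sequence: 8 steps (steps 1, 2, 5, 6, 7, 8, 9, 10); the ring A branch (steps 3 and 4) leaves at 5 and rejoins in step 8.

**Step 1 (key step).** The conjugate addition may revert, and 2 may be consumed by base-induced self-condensation through its dienolate, or 1 by self-condensation, before the ring closes. The fallback changes the pairing of donor and acceptor. It does not set out from a numbered compound, because two other commercial compounds take the place of 1 and 2; it comes back to the route at 4. Dimethyl propanedioate F1 and (E)-hex-4-en-3-one F2 would be combined with NaOMe in MeOH at reflux. The malonate adds to the enone, a far better acceptor than a crotonate, to give dimethyl 2-(4-oxohexan-2-yl)propanedioate F3 (not isolated). The ethyl ketone enolate of F3 then closes on one malonate ester in the same six-membered Claisen mode and should give 4 with identical constitution.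

**Step 2.** Hydrogen may be passed between substrate molecules instead of being released (disproportionation with reductive loss of a ring oxygen), and at the temperature needed the β-keto ester may lose methanol. The fallback sets out from 4 and returns at 5 and replaces dehydrogenation by halogenation–dehydrohalogenation. Bromine (2 equiv) in acetic acid should brominate an enolisable position, eliminate HBr to the aromatic ring and substitute the one free ring position, giving methyl 3-bromo-4,6-dihydroxy-2,5-dimethylbenzoate F4. Hydrogenolysis of the carbon–bromine bond (H2, 10% Pd/C, NaOAc, MeOH, rt) should then give 5.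

**Step 8.** Acyl transfer between two crowded partners may be slow, which would give the acylium species time to attack the free C3' position of another acid molecule (self-acylation) or allow acid-induced loss of the benzyl group. The fallback sets out from 10 and returns at 12 and replaces the transient mixed anhydride by an isolated acyl halide used under basic conditions. Oxalyl chloride with catalytic DMF in CH2Cl2 should convert 10 into 4-(benzyloxy)-2-methoxy-3,6-dimethylbenzoyl chloride F5. F5 would be combined with 7, Et3N and catalytic 4-(dimethylamino)pyridine in CH2Cl2; the more acidic, non-hydrogen-bonded C4 hydroxyl of 7 should be acylated to give 12.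

**Step 10.** Chlorination may run on after the single C–H is consumed, or start by ipso attack at methyl-bearing carbons of either phenolic ring (dearomatisation), if C3' reacts sluggishly because of the carbonyl group para to the C4' hydroxyl. The fallback sets out from 9 and returns at 14 and brings the chlorine in before the rings are joined, where only one arene is present.
- NCS with catalytic acid in MeCN should chlorinate the one free position of 9 (ortho to the benzyloxy and para to the methoxy group) to give methyl 4-(benzyloxy)-3-chloro-6-methoxy-2,5-dimethylbenzoate F6.
- Saponification as in step 7 should give 4-(benzyloxy)-3-chloro-6-methoxy-2,5-dimethylbenzoic acid F7.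
- Trifluoroacetic anhydride in toluene should form 4-(benzyloxy)-3-chloro-6-methoxy-2,5-dimethylbenzoic trifluoroacetic anhydride F8 (not isolated), which should acylate 7 to methyl 4-{[4-(benzyloxy)-3-chloro-6-methoxy-2,5-dimethylbenzoyl]oxy}-2-hydroxy-3,5,6-trimethylbenzoate F9.
- Hydrogenolysis of the benzyl ether of F9 (H2, 10% Pd/C, EtOAc, no base, stopped after one equivalent of hydrogen) should give 14; the chlorine, flanked by two ortho substituents and in a base-free medium, is expected to be retained.

## Further compounds

F1 | step 1 | dimethyl propanedioate | COC(=O)CC(=O)OC
F2 | step 1 | (E)-hex-4-en-3-one | CCC(=O)/C=C/C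
F3 | step 1 | dimethyl 2-(4-oxohexan-2-yl)propanedioate (racemic) | CCC(=O)CC(C)C(C(=O)OC)C(=O)OC
F4 | step 2 | methyl 3-bromo-4,6-dihydroxy-2,5-dimethylbenzoate | COC(=O)c1c(C)c(Br)c(O)c(C)c1O
F5 | step 8 | 4-(benzyloxy)-2-methoxy-3,6-dimethylbenzoyl chloride | O=C(Cl)c1c(C)cc(OCc2ccccc2)c(C)c1OC
F6 | step 10 | methyl 4-(benzyloxy)-3-chloro-6-methoxy-2,5-dimethylbenzoate | COC(=O)c1c(C)c(Cl)c(OCc2ccccc2)c(C)c1OC
F7 | step 10 | 4-(benzyloxy)-3-chloro-6-methoxy-2,5-dimethylbenzoic acid | OC(=O)c1c(C)c(Cl)c(OCc2ccccc2)c(C)c1OC
F8 | step 10 | 4-(benzyloxy)-3-chloro-6-methoxy-2,5-dimethylbenzoic trifluoroacetic anhydride | O=C(OC(=O)C(F)(F)F)c1c(C)c(Cl)c(OCc2ccccc2)c(C)c1OC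
F9 | step 10 | methyl 4-{[4-(benzyloxy)-3-chloro-6-methoxy-2,5-dimethylbenzoyl]oxy}-2-hydroxy-3,5,6-trimethylbenzoate | COC(=O)c1c(C)c(C)c(OC(=O)c2c(C)c(Cl)c(OCc3ccccc3)c(C)c2OC)c(C)c1O
A1 | alternative 1 | 2-methoxy-3,6-dimethyl-4-(triisopropylsilyloxy)benzoic acid | COc1c(C(=O)O)c(C)cc(O[Si](C(C)C)(C(C)C)C(C)C)c1C
A2 | alternative 1 | 2-iodo-3-methoxy-4-methyl-5-(triisopropylsilyloxy)phenyl trifluoromethanesulfonate | COc1c(I)c(OS(=O)(=O)C(F)(F)F)cc(O[Si](C(C)C)(C(C)C)C(C)C)c1C
A3 | alternative 2 | 2,4,5-trimethyl-3-(triisopropylsilyloxy)phenol | Cc1c(C)cc(O)c(C)c1O[Si](C(C)C)(C(C)C)C(C)C
A4 | alternative 2 | 2,3-dimethylcyclobut-2-en-1-one | CC1=C(C)C(=O)C1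
A5 | alternative 2 | triisopropyl(prop-1-yn-1-yloxy)silane | CC#CO[Si](C(C)C)(C(C)C)C(C)C
A6 | alternative 3 | methyl 2-hydroxy-4-[(4-hydroxy-2-methoxy-3,6-dimethylbenzoyl)oxy]-3,5,6-trimethylbenzoate (identical with 13) | COC(=O)c1c(C)c(C)c(OC(=O)c2c(C)cc(O)c(C)c2OC)c(C)c1O
A7 | alternative 3 | methyl 4-(but-2-ynoyloxy)-2-hydroxy-3,5,6-trimethylbenzoate | CC#CC(=O)Oc1c(C)c(C)c(C(=O)OC)c(O)c1C
A8 | alternative 3 | [(4,4-dimethoxy-3-methylbuta-1,3-dien-2-yl)oxy]trimethylsilane | COC(OC)=C(C)C(=C)O[Si](C)(C)C
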